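Amounts first: each starting material lost becomes a target at the price of one reagent, and each target that goes on to over-reaction product costs a second reagent. So, leaving ended chains aside, with e equivalents charged, c(starting material) = ((2 − e)·100 − c(target) + c(reagent))/2, all in percent of the starting material charged.

| setting | theta | flask |
|---|---|---|
| starting material | 0.10 M | 0.10 M |
| reagent | 1 equiv | 1.00 equiv |
| initiator | 5 mol% | 5 mol% |
| remark | the very flask that is asked about, followed so far |  |
| time |  | 12 min |

theta run (percent of the starting material charged)

| time / s | over-reaction product / % | first chain carrier / % | target / % | starting material / % |
|---|---|---|---|---|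
| 10.0 | 0 | 0 | 0.4 | 99.0 |
| 20.0 | 0.1 | 0.6 | 2.2 | 98.9 |
| 40.0 | 1.5 | 0.5 | 4.8 | 95.3 |
| 60.0 | 2.1 | 0.4 | 3.9 | 93.7 |
| 80.0 | 1.6 | 0 | 7.4 | 88.6 |

(each reading ± 1 percentage point)

- a species is counted by the starting material in it: one ended chains A counts as two
- the numbers in the tables scatter by 1 percentage point (one standard deviation)
- candidate steps: initiator -> 2 initiating radical; starting material + initiating radical -> capped initiator + first chain carrier; reagent + first chain carrier -> target + second chain carrier; starting material + second chain carrier -> by-product + first chain carrier; 2 first chain carrier -> ended chains A; 2 second chain carrier -> ended chains B; reagent + target -> over-reaction product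

- the species that holds most of what was charged as starting material, at 12 min (over-reaction product / first chain carrier / target / starting material)
- the largest share itself, whichever of these holds it, in percent of the starting material charged

The readings from 40.0 s to 80.0 s let me leave ended chains aside: summed, the losses of starting material come to 22.4%, and target plus over-reaction product come to 21.3%, with each reading scattering by 1 percentage point.

My first way uses starting material alone: a constant of 0.00124 s⁻¹, held steady, leaves 40.8% in this flask at 12 min.

My second way uses the other two species. Product forms at 0.00118 s⁻¹ of the charge, and 24.4% of it is over-reaction product at a mean time of 60.0 s. Doubling that share and dividing by the mean time gives a pseudo-first-order loss of target near 0.00814 s⁻¹, and the ratio of these two early rates, frozen, is 14.5%, which I take as a rough estimate of target at the end. Putting this estimate and zero reagent into the balance at one equivalent gives 42.7%, the reagent ledger: the starting material left once the reagent bill is paid.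

The two ways use different readings and lie 1.9 points apart. The first way's conversion would bill 104% of the reagent charge, so the ends join near 12 min, and I commit to 42.7%.

The forecast names starting material at 48%, range 36% to 62%, and its ground reads “the single equivalent of reagent is wasted and the chain slows”. The flask gives starting material at 43.2%, with over-reaction product at 32.9% and target at 23.5%.

    initiator → 2 initiating radical (k = 0.0120 min⁻¹)
    starting material + initiating radical → capped initiator + first chain carrier (k = 2.40 × 10⁶ M⁻¹ s⁻¹)
    reagent + first chain carrier → target + second chain carrier (k = 46000 M⁻¹ s⁻¹)
    starting material + second chain carrier → by-product + first chain carrier (k = 24000 M⁻¹ s⁻¹)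
    2 first chain carrier → ended chains A (k = 2.00 × 10⁸ M⁻¹ s⁻¹)
    2 second chain carrier → ended chains B (k = 2.50 × 10⁸ M⁻¹ s⁻¹)
    reagent + target → over-reaction product (k = 4.40 M⁻¹ min⁻¹)

In this flask, the chain step making target had 67% of its turnover behind it at 6.00 min, while reagent stood at 42.1% of its charge. Reagent + target then carried over-reaction product to 32.9% by 12.0 min, with reagent at 10.8%. Correcting the ledger with the simulated target and reagent gives 43.7%. In the neighbour flask with 1.70 equiv of reagent, target 12.0% and reagent 31.3% of its charge, the corrected ledger gives 35.6%, and that flask holds 35.5% starting material.

The earlier runs and the new flask come from a simulation from invented constants.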